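**Retrosynthetic overview**
1. Target triacid 10 ⇐ trimethyl ester 8 by threefold SN2 O‑demethylation; the C16=CH2 of 8 ⇐ 16‑norketone 7 by methylenation.
2. The cis‑2β,3β‑diol of 7 ⇐ β‑face OsO4 dihydroxylation of Δ2‑alkene 6; 6 ⇐ anti‑dehydration of the axial 3β‑alcohol of norketone 4.
3. 4 ⇐ the natural 3β‑hydroxy triacid 1 by esterification and Lemieux–Johnson cleavage, which hides the 16‑ene while OsO4 works on ring A.
4. Ring order: no ring is built. Rings A, B, C and D and seven of the nine stereocentres arrive intact in 1; only C2 and C3 are set (step 4).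

Assumption: the fermentation‑derived 3β‑hydroxy C20 gibberellin triacid 1 (number 13 of the gibberellin A series, a Gibberella fujikuroi metabolite sold as a plant‑hormone standard) counts as commercially available. The shortest defensible route is then a six‑step relay from it, not a de novo construction of the ring system. The route is reasoned from first principles and analogy, not run. Locants and α/β descriptors follow the usual gibberellin drawing (C19, C20 α; C18, H‑5, H‑9 β); the SMILES strings are definitive.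

**Step 1**
Reactants: 1 3β‑hydroxygibberell‑16‑ene‑7,19,20‑trioic acid
Product: 2 trimethyl 3β‑hydroxygibberell‑16‑ene‑7,19,20‑trioate
Conditions: TMSCHN2 (4.5 equiv), toluene/MeOH 4:1, 0 °C → rt
Reagents that add atoms: trimethylsilyldiazomethane, C[Si](C)(C)C=[N+]=[N-]
Why: Diazoalkane esterification methylates the three carboxylic acids at oxygen (insensitive to the hindrance at C19 and C20), leaves the axial 3β‑alcohol free and protects the acids before the C3 chemistry, with no stereocentre touched.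

**Step 2**
Reactants: 2 trimethyl 3β‑hydroxygibberell‑16‑ene‑7,19,20‑trioate
Product: 4 trimethyl 3β‑hydroxy‑16‑oxo‑17‑norgibberellane‑7,19,20‑trioate, via 16,17-diol 3 (not isolated)
Conditions: OsO4 (2 mol %), NaIO4 (3 equiv), THF/H2O 2:1, rt
Reagents that add atoms: osmium tetroxide, O=[Os](=O)(=O)=O; sodium periodate, [Na+].[O-]I(=O)(=O)=O
Why: Lemieux–Johnson oxidation, in which OsO4 dihydroxylates the only alkene on its exo face to diol 3 and NaIO4 cleaves the glycol in the same pot, so that C17 is removed and the exocyclic alkene is stored as a ketone while ring A is later osmylated (the C16 centre of 3 is destroyed again).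

**Step 3**
Reactants: 4 trimethyl 3β‑hydroxy‑16‑oxo‑17‑norgibberellane‑7,19,20‑trioate
Product: 6 trimethyl 16‑oxo‑17‑norgibberell‑2‑ene‑7,19,20‑trioate, via 3β-O-dichlorophosphate 5 (not isolated)
Conditions: POCl3 (5 equiv), pyridine, 0 → 80 °C
Reagents that add atoms: none
Why: POCl3/pyridine dehydration is an anti‑periplanar bimolecular elimination in which the axial 3β‑dichlorophosphate leaves together with the trans‑diaxial H‑2α, and since C4 is quaternary and carries an electron‑poor ester that disfavours cationic 1,2‑shifts, only the Δ2‑alkene can form.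

**Step 4**
Reactants: 6 trimethyl 16‑oxo‑17‑norgibberell‑2‑ene‑7,19,20‑trioate
Product: 7 trimethyl 2β,3β‑dihydroxy‑16‑oxo‑17‑norgibberellane‑7,19,20‑trioate
Conditions: OsO4 (5 mol %), NMO (1.5 equiv), acetone/H2O 5:1, rt
Reagents that add atoms: osmium tetroxide, O=[Os](=O)(=O)=O; N-methylmorpholine N-oxide, C[N+]1([O-])CCOCC1; water, O
Why: Upjohn syn‑dihydroxylation, in which the α face of the Δ2‑alkene is screened by the pseudoaxial 4α‑ester and the axial 10α‑ester so that OsO4 adds on the β face and sets C2 and C3 together as the cis‑2β,3β‑diol (3‑OH axial, 2‑OH equatorial).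

**Step 5**
Reactants: 7 trimethyl 2β,3β‑dihydroxy‑16‑oxo‑17‑norgibberellane‑7,19,20‑trioate
Product: 8 trimethyl 2β,3β‑dihydroxygibberell‑16‑ene‑7,19,20‑trioate
Conditions: Zn, CH2Br2, TiCl4 (reagent pre‑formed in THF, 5 °C; excess), then 7 in CH2Cl2, rt
Reagents that add atoms: dibromomethane, BrCBr
Why: Lombardo methylenation with the non‑basic Zn/CH2Br2/TiCl4 reagent turns the 16‑ketone back into the exocyclic alkene without attacking the esters or provoking retro‑aldol epimerisation at the 3β‑hydroxy ester, the excess reagent absorbing the free diol and no stereocentre being formed.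

**Step 6**
Reactants: 8 trimethyl 2β,3β‑dihydroxygibberell‑16‑ene‑7,19,20‑trioate
Product: 10 2β,3β‑dihydroxygibberell‑16‑ene‑7,19,20‑trioic acid, via trilithium tricarboxylate 9 (not isolated)
Conditions: LiSPr (10 equiv, from n‑PrSH + n‑BuLi, THF, 0 °C), HMPA, rt → 50 °C, argon; then 1 M HCl to pH 3, 0 °C
Reagents that add atoms: none
Why: SN2 O‑demethylation by thiolate attacks the methyl carbons, so the hindrance at the C19 and C20 carbonyls does not matter, while the weakly basic, non‑hydrolytic medium spares the exocyclic alkene and the retro‑aldol‑prone C3 centre, and acidification of the tricarboxylate gives the triacid.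

**Compound list**
1 | 3β‑hydroxygibberell‑16‑ene‑7,19,20‑trioic acid (natural 3β‑hydroxy C20 gibberellin triacid; number 13 of the gibberellin A series) | C=C1C[C@]23C[C@H]1CC[C@H]2[C@]1(C(=O)O)CC[C@H](O)[C@@](C)(C(=O)O)[C@H]1[C@@H]3C(=O)O | starting material
2 | trimethyl 3β‑hydroxygibberell‑16‑ene‑7,19,20‑trioate (trimethyl ester of 1) | C=C1C[C@]23C[C@H]1CC[C@H]2[C@]1(C(=O)OC)CC[C@H](O)[C@@](C)(C(=O)OC)[C@H]1[C@@H]3C(=O)OC | intermediate
3 | trimethyl (16R)‑3β,16,17‑trihydroxygibberellane‑7,19,20‑trioate (C16 hydroxyl exo, syn to C14) | OC[C@@]1(O)C[C@]23C[C@H]1CC[C@H]2[C@]1(C(=O)OC)CC[C@H](O)[C@@](C)(C(=O)OC)[C@H]1[C@@H]3C(=O)OC | intermediate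
4 | trimethyl 3β‑hydroxy‑16‑oxo‑17‑norgibberellane‑7,19,20‑trioate (16‑norketone, 3β‑OH) | O=C1C[C@]23C[C@H]1CC[C@H]2[C@]1(C(=O)OC)CC[C@H](O)[C@@](C)(C(=O)OC)[C@H]1[C@@H]3C(=O)OC | intermediate
5 | 3β‑O‑dichlorophosphate of 4 | O=C1C[C@]23C[C@H]1CC[C@H]2[C@]1(C(=O)OC)CC[C@H](OP(=O)(Cl)Cl)[C@@](C)(C(=O)OC)[C@H]1[C@@H]3C(=O)OC | intermediate
6 | trimethyl 16‑oxo‑17‑norgibberell‑2‑ene‑7,19,20‑trioate (Δ2‑alkene norketone) | O=C1C[C@]23C[C@H]1CC[C@H]2[C@]1(C(=O)OC)CC=C[C@@](C)(C(=O)OC)[C@H]1[C@@H]3C(=O)OC | intermediate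
7 | trimethyl 2β,3β‑dihydroxy‑16‑oxo‑17‑norgibberellane‑7,19,20‑trioate (2β,3β‑diol norketone) | O=C1C[C@]23C[C@H]1CC[C@H]2[C@]1(C(=O)OC)C[C@H](O)[C@H](O)[C@@](C)(C(=O)OC)[C@H]1[C@@H]3C(=O)OC | intermediate
8 | trimethyl 2β,3β‑dihydroxygibberell‑16‑ene‑7,19,20‑trioate (trimethyl ester of the target) | C=C1C[C@]23C[C@H]1CC[C@H]2[C@]1(C(=O)OC)C[C@H](O)[C@H](O)[C@@](C)(C(=O)OC)[C@H]1[C@@H]3C(=O)OC | intermediate
9 | trilithium 2β,3β‑dihydroxygibberell‑16‑ene‑7,19,20‑trioate | C=C1C[C@]23C[C@H]1CC[C@H]2[C@]1(C(=O)[O-])C[C@H](O)[C@H](O)[C@@](C)(C(=O)[O-])[C@H]1[C@@H]3C(=O)[O-].[Li+].[Li+].[Li+] | intermediate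
10 | 2β,3β‑dihydroxygibberell‑16‑ene‑7,19,20‑trioic acid (the target gibberellin, number 43 of the gibberellin A series) | C=C1C[C@]23C[C@H]1CC[C@H]2[C@]1(C(=O)O)C[C@H](O)[C@H](O)[C@@](C)(C(=O)O)[C@H]1[C@@H]3C(=O)O | target

**Totals**
Total step count: 6. Longest linear sequence: 6 (fully linear from 1).

**Three steps most likely to fail**

First, step 3, the dehydration. The base must reach H‑2α between the two axial esters, and a 3α‑chloride or a rearranged product could compete. The fallback sets out from 4 and comes back at 6, and replaces the base‑mediated anti elimination by a thermal syn elimination that uses the exposed equatorial H‑2β. Norketone 4 is acylated with O‑(4‑methylphenyl) chlorothionoformate (pyridine, DMAP, CH2Cl2, rt) to the 3β‑O‑(4‑methylphenoxy)thiocarbonyl derivative of 4 F1. Heating this in 1,2‑dichlorobenzene at 170 °C triggers a Chugaev‑type Ei elimination that expels COS and 4‑methylphenol and can only give the Δ2‑alkene 6.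

Second, step 4, the osmylation. The alkene sits next to a quaternary carbon, so turnover may stall, and the facial argument is untested. The fallback sets out from 2 and comes back at 8; it builds the diol by enolate chemistry and never touches the 16‑ene, so steps 2, 3 and 5 fall away. Ester 2 is oxidised with Dess–Martin periodinane (CH2Cl2, rt) to trimethyl 3‑oxogibberell‑16‑ene‑7,19,20‑trioate F2. KN(SiMe3)2 (THF, −78 °C) deprotonates C2, the only enolisable side of the ketone, and 2‑(benzenesulfonyl)‑3‑phenyloxaziridine hydroxylates the enolate on the open β face (Davis oxidation) to trimethyl 2β‑hydroxy‑3‑oxogibberell‑16‑ene‑7,19,20‑trioate F3. KBH(s‑Bu)3 (THF, −78 °C) then attacks equatorially from the α side to give the axial 3β‑alcohol, which is 8. This reduction is itself the weak point of the fallback; any 3α‑epimer is removed by chromatography.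

Third, step 6, the triple demethylation. The third SN2 may stall on the growing polyanion, or the thiolate may damage the product. The fallback sets out from 1 and comes back at 10, and changes the protecting group so that the last step is a mild acetal hydrolysis. Triacid 1 is alkylated with chloromethyl methyl ether (i‑Pr2NEt, CH2Cl2, 0 °C) to tris(methoxymethyl) 3β‑hydroxygibberell‑16‑ene‑7,19,20‑trioate F4. The operations of steps 2 to 5 are then repeated unchanged. Lemieux–Johnson cleavage runs through tris(methoxymethyl) (16R)‑3β,16,17‑trihydroxygibberellane‑7,19,20‑trioate F5 (not isolated) to tris(methoxymethyl) 3β‑hydroxy‑16‑oxo‑17‑norgibberellane‑7,19,20‑trioate F6. POCl3/pyridine runs through the 3β‑O‑dichlorophosphate of the tris(methoxymethyl) ester norketone F7 (not isolated) to tris(methoxymethyl) 16‑oxo‑17‑norgibberell‑2‑ene‑7,19,20‑trioate F8. Osmylation gives tris(methoxymethyl) 2β,3β‑dihydroxy‑16‑oxo‑17‑norgibberellane‑7,19,20‑trioate F9, and Zn/CH2Br2/TiCl4 methylenation gives tris(methoxymethyl) 2β,3β‑dihydroxygibberell‑16‑ene‑7,19,20‑trioate F10. Finally 1 M HCl in THF/H2O at rt cleaves the three acetal esters, independent of hindrance at the carbonyls, and gives 10.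

**Further compounds**
F1 | step 3 | 3β‑O‑(4‑methylphenoxy)thiocarbonyl derivative of 4 | O=C1C[C@]23C[C@H]1CC[C@H]2[C@]1(C(=O)OC)CC[C@H](OC(=S)Oc4ccc(C)cc4)[C@@](C)(C(=O)OC)[C@H]1[C@@H]3C(=O)OC
F2 | step 4 | trimethyl 3‑oxogibberell‑16‑ene‑7,19,20‑trioate | C=C1C[C@]23C[C@H]1CC[C@H]2[C@]1(C(=O)OC)CCC(=O)[C@@](C)(C(=O)OC)[C@H]1[C@@H]3C(=O)OC
F3 | step 4 | trimethyl 2β‑hydroxy‑3‑oxogibberell‑16‑ene‑7,19,20‑trioate | C=C1C[C@]23C[C@H]1CC[C@H]2[C@]1(C(=O)OC)C[C@H](O)C(=O)[C@@](C)(C(=O)OC)[C@H]1[C@@H]3C(=O)OC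
F4 | step 6 | tris(methoxymethyl) 3β‑hydroxygibberell‑16‑ene‑7,19,20‑trioate | C=C1C[C@]23C[C@H]1CC[C@H]2[C@]1(C(=O)OCOC)CC[C@H](O)[C@@](C)(C(=O)OCOC)[C@H]1[C@@H]3C(=O)OCOC
F5 | step 6 | tris(methoxymethyl) (16R)‑3β,16,17‑trihydroxygibberellane‑7,19,20‑trioate | OC[C@@]1(O)C[C@]23C[C@H]1CC[C@H]2[C@]1(C(=O)OCOC)CC[C@H](O)[C@@](C)(C(=O)OCOC)[C@H]1[C@@H]3C(=O)OCOC
F6 | step 6 | tris(methoxymethyl) 3β‑hydroxy‑16‑oxo‑17‑norgibberellane‑7,19,20‑trioate | O=C1C[C@]23C[C@H]1CC[C@H]2[C@]1(C(=O)OCOC)CC[C@H](O)[C@@](C)(C(=O)OCOC)[C@H]1[C@@H]3C(=O)OCOC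
F7 | step 6 | 3β‑O‑dichlorophosphate of the tris(methoxymethyl) ester norketone | O=C1C[C@]23C[C@H]1CC[C@H]2[C@]1(C(=O)OCOC)CC[C@H](OP(=O)(Cl)Cl)[C@@](C)(C(=O)OCOC)[C@H]1[C@@H]3C(=O)OCOC
F8 | step 6 | tris(methoxymethyl) 16‑oxo‑17‑norgibberell‑2‑ene‑7,19,20‑trioate | O=C1C[C@]23C[C@H]1CC[C@H]2[C@]1(C(=O)OCOC)CC=C[C@@](C)(C(=O)OCOC)[C@H]1[C@@H]3C(=O)OCOC
F9 | step 6 | tris(methoxymethyl) 2β,3β‑dihydroxy‑16‑oxo‑17‑norgibberellane‑7,19,20‑trioate | O=C1C[C@]23C[C@H]1CC[C@H]2[C@]1(C(=O)OCOC)C[C@H](O)[C@H](O)[C@@](C)(C(=O)OCOC)[C@H]1[C@@H]3C(=O)OCOC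
F10 | step 6 | tris(methoxymethyl) 2β,3β‑dihydroxygibberell‑16‑ene‑7,19,20‑trioate | C=C1C[C@]23C[C@H]1CC[C@H]2[C@]1(C(=O)OCOC)C[C@H](O)[C@H](O)[C@@](C)(C(=O)OCOC)[C@H]1[C@@H]3C(=O)OCOC
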